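**Plan**

- Retrosynthesis: the C8–C(=O) bond between ring A and the 3-(4-methoxyphenyl)propanoyl chain is cut first, giving the unprotected lactone 5 and the phenyl ester 9. Ester 9 is cut at its ester C–O bond (acid 6, phenol 7), and 5 is traced back through its benzyl ethers to the flat coumarin 1 by removing the C4–H bond.
- Enabling feature: in ring A (the benzo ring, chroman-2-one numbering) C8 is the only unsubstituted carbon para to a free hydroxyl (C5–OH) and is also ortho to C7–OH. C6 lies between the two hydroxyls and is para only to the acylated oxygen on C8a, so an acyltransferase that acylates resorcinols para to a phenolate oxygen can address C8 alone.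
- Forward order: both rings are present in 1 and none is formed. Compound 1 is benzylated on both hydroxyls, C3=C4 is reduced, the benzyl groups are removed, and the acyl chain is joined to C8 last with the separately made donor 9.
- Stereochemistry: the only stereocenter, C4, is set by ligand-controlled delivery of hydride from a chiral bisphosphine–CuH catalyst to C4 of the coumarin. It is carried unchanged through hydrogenolysis and the enzymatic acylation.

Key step: step 5

Assumption: (S)-DTBM-SEGPHOS is taken as the ligand enantiomer that delivers hydride to the C4 face leading to the S lactone (the (R) ligand replaces it without other change if a trial shows the opposite sense), and an acyltransferase variant accepting donor 9 and acceptor 5 is taken to be obtainable by screening.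

**Route**

Step 1
Reactants: 1 5,7-dihydroxy-4-phenylcoumarin; 2 benzyl bromide
Product: 3 5,7-bis(benzyloxy)-4-phenylcoumarin
Conditions: BnBr (2.5 equiv), K2CO3 (3 equiv), DMF, 60 °C
Reagents that add atoms: benzyl bromide (second equivalent), BrCc1ccccc1
Why: twofold Williamson ether synthesis in which each of the two phenoxides is O-alkylated by one molecule of the reactive benzylic bromide, masking the acidic hydroxyls that would otherwise consume hydride and silane in the reduction.

Step 2
Reactants: 3 5,7-bis(benzyloxy)-4-phenylcoumarin
Product: 4 (S)-5,7-bis(benzyloxy)-4-phenylchroman-2-one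
Conditions: Cu(OAc)2·H2O (3 mol %), (S)-DTBM-SEGPHOS (3.3 mol %), HSiMe(OEt)2 (1.2 equiv), t-BuOH (1.2 equiv), toluene, 0 °C to rt; aq NH4Cl
Reagents that add atoms: none
Why: CuH-catalysed asymmetric conjugate reduction with a hydrosilane, a reaction established for 4-arylcoumarins, in which the bulky chiral bisphosphine on CuH selects the face of C4 that receives hydride and so sets the S centre, tert-butanol protonates the copper enolate at C3, and keeping the silane near one equivalent guards the aryl lactone against 1,2-reduction.

Step 3
Reactants: 4 (S)-5,7-bis(benzyloxy)-4-phenylchroman-2-one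
Product: 5 (S)-5,7-dihydroxy-4-phenylchroman-2-one
Conditions: H2 (1 atm), 10% Pd/C (palladium on carbon), EtOAc, rt
Reagents that add atoms: none
Why: hydrogenolysis of aryl benzyl ethers under neutral, alcohol-free conditions should free both phenols while the aryl lactone and the C4 centre, which carries only C–C and C–H bonds, stay intact.

Step 4
Reactants: 6 3-(4-methoxyphenyl)propanoic acid; 7 phenol
Product: 9 phenyl 3-(4-methoxyphenyl)propanoate, via O-acylisourea 8 (not isolated)
Conditions: DCC (1.1 equiv), DMAP (10 mol %), CH2Cl2, 0 °C to rt
Reagents that add atoms: none
Why: Steglich esterification in which the carbodiimide activates the acid as its O-acylisourea and DMAP relays the acyl group to the weakly nucleophilic phenol, giving the activated aryl ester needed as enzymatic acyl donor.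

Step 5
Reactants: 5 (S)-5,7-dihydroxy-4-phenylchroman-2-one; 9 phenyl 3-(4-methoxyphenyl)propanoate
Product: 10 (S)-5,7-dihydroxy-8-[3-(4-methoxyphenyl)propanoyl]-4-phenylchroman-2-one (target)
Conditions: engineered Pseudomonas protegens acyltransferase (PhlA/PhlB/PhlC complex, donor-pocket variant, cell-free extract), 9 (3 equiv), KH2PO4/K2HPO4 buffer (50 mM, pH 7.0), DMSO (15% v/v), 30 °C; then pH 3, EtOAc extraction, chromatography
Reagents that add atoms: none
Why: Proposed new method: the phenyl ester 9 acylates the active-site cysteine of the acyltransferase with loss of phenol, ring A of 5 binds as a phenolate, and its carbon C8 (ortho to the C7 oxygen, para to the C5 oxygen) attacks the thioester carbonyl, after which loss of the C8 proton restores the aromatic ring and frees the thiol. The closest known reaction type is the cofactor-free biocatalytic Friedel–Crafts C-acylation of resorcinols and of monoacetylphloroglucinol by the wild-type enzyme with phenyl or isopropenyl esters as donors, and what is new is the long arylpropanoyl donor together with a bicyclic lactone acceptor, so a variant with a widened donor channel and acceptor site has to be found by screening. No ring is closed and no stereocenter is created, and the S centre at C4 is neither acidic nor close to the reacting carbon, so it should pass through unchanged at pH 7. The step needs C8 over C6 and C- over O-acylation: the enzyme presents to the acyl-enzyme only a carbon lying para to a phenolate oxygen, which in 5 is C8 because C6 sits between the two hydroxyls and C4a is substituted, and an O-acyl product is itself an aryl ester that the enzyme can take up again as a donor, so the hydrogen-bonded C8 ketone is the end point. The lactone oxygen on C8a keeps ring A at least as electron-rich as the natural acceptor, and pH 7.0 with a short reaction time is chosen so that the aryl lactone does not open to the symmetric phloroglucinol acid, which would erase the difference between C6 and C8.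

**Compound list**

1 | 5,7-dihydroxy-4-phenylcoumarin (5,7-dihydroxy-4-phenyl-2H-chromen-2-one) | O=c1cc(-c2ccccc2)c2c(O)cc(O)cc2o1 | starting material
2 | benzyl bromide | BrCc1ccccc1 | starting material
3 | 5,7-bis(benzyloxy)-4-phenylcoumarin | O=c1cc(-c2ccccc2)c2c(OCc3ccccc3)cc(OCc3ccccc3)cc2o1 | intermediate
4 | (S)-5,7-bis(benzyloxy)-4-phenylchroman-2-one | O(Cc1ccccc1)c1cc(OCc2ccccc2)c2c(c1)OC(=O)C[C@H]2c1ccccc1 | intermediate
5 | (S)-5,7-dihydroxy-4-phenylchroman-2-one | Oc1cc(O)c2c(c1)OC(=O)C[C@H]2c1ccccc1 | intermediate
6 | 3-(4-methoxyphenyl)propanoic acid | COc1ccc(CCC(=O)O)cc1 | starting material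
7 | phenol | Oc1ccccc1 | starting material
8 | O-acylisourea from 6 and DCC, N,N'-dicyclohexyl-O-[3-(4-methoxyphenyl)propanoyl]isourea (not isolated) | COc1ccc(CCC(=O)OC(=NC2CCCCC2)NC2CCCCC2)cc1 | intermediate
9 | phenyl 3-(4-methoxyphenyl)propanoate | COc1ccc(CCC(=O)Oc2ccccc2)cc1 | intermediate
10 | (S)-5,7-dihydroxy-8-[3-(4-methoxyphenyl)propanoyl]-4-phenylchroman-2-one | COc1ccc(CCC(=O)c2c(O)cc(O)c3c2OC(=O)C[C@H]3c2ccccc2)cc1 | target

**Step count**

Total steps: 5. Longest linear sequence: 4 steps (steps 1, 2, 3 and 5); step 4 prepares the donor in parallel.

**Steps most likely to fail**

Step 5 (proposed new method). The acyl-enzyme may fail to form with the long donor, or may be hydrolysed faster than the bulky acceptor intercepts it. Slow opening of the aryl lactone in buffer would also make ring A symmetric and scramble the site of acylation. The fallback is a Houben–Hoesch acylation that sets out from 5 and returns to the route at 10. Compound 5 and commercial 3-(4-methoxyphenyl)propanenitrile (COc1ccc(CCC#N)cc1) are treated with dry HCl and ZnCl2 in Et2O/dioxane at 0 °C. This should give the ketiminium chloride (S)-8-[1-iminio-3-(4-methoxyphenyl)propyl]-5,7-dihydroxy-4-phenylchroman-2-one chloride F1. Hydrolysis of F1 in water at 80 °C should give 10, and the acidic medium keeps the lactone closed. The usual preference of resorcinols for attack para to a hydroxyl directs the nitrilium electrophile to C8. Material acylated at C6 would be removed by chromatography.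

Step 2. The same CuH may reduce the aryl lactone carbonyl (1,2-reduction) after the conjugate reduction. Facial discrimination may also weaken because the peri benzyloxy group at C5 twists the C4 phenyl ring out of the coumarin plane. The fallback forms the C4–phenyl bond instead of the C4–H bond; it sets out from benzyl bromide 2 and returns at 4. Commercial 5,7-dihydroxycoumarin (O=c1ccc2c(O)cc(O)cc2o1) is benzylated with two equivalents of 2 (K2CO3, DMF, 60 °C) to give 5,7-bis(benzyloxy)coumarin F2. Hayashi–Miyaura conjugate addition of phenylboronic acid (OB(O)c1ccccc1) to F2 with Rh(acac)(C2H4)2 and (S)-SEGPHOS in dioxane/water at 60 °C should then give 4. No hydride is present, so over-reduction cannot occur, and the aryl–rhodium insertion step controls the face; the (S) ligand is expected to give the S product, in line with the sense known for simple coumarins.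

Step 3. Cleavage of the shielded C5 benzyl ether may be slow. Long contact with palladium and hydrogen could then erode the configuration by exchange of the doubly benzylic C4–H on the metal surface, and any alcohol co-solvent added to speed the reaction could open the lactone. The fallback replaces benzyl by silyl protection and avoids palladium and hydrogen; it sets out from 1 and returns at 5. Compound 1 is silylated (TBSCl, imidazole, DMF, rt) to 5,7-bis(tert-butyldimethylsilyloxy)-4-phenylcoumarin F3. The reduction of step 2 applied to F3 should give (S)-5,7-bis(tert-butyldimethylsilyloxy)-4-phenylchroman-2-one F4. HF·pyridine in THF at 0 °C should then cleave both aryl silyl ethers of F4 under mildly acidic conditions to give 5.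

**Further compounds**

F1 | step 5 | (S)-8-[1-iminio-3-(4-methoxyphenyl)propyl]-5,7-dihydroxy-4-phenylchroman-2-one chloride | COc1ccc(CCC(=[NH2+])c2c(O)cc(O)c3c2OC(=O)C[C@H]3c2ccccc2)cc1.[Cl-]
F2 | step 2 | 5,7-bis(benzyloxy)coumarin | O=c1ccc2c(OCc3ccccc3)cc(OCc3ccccc3)cc2o1
F3 | step 3 | 5,7-bis(tert-butyldimethylsilyloxy)-4-phenylcoumarin | O=c1cc(-c2ccccc2)c2c(O[Si](C)(C)C(C)(C)C)cc(O[Si](C)(C)C(C)(C)C)cc2o1
F4 | step 3 | (S)-5,7-bis(tert-butyldimethylsilyloxy)-4-phenylchroman-2-one | CC(C)(C)[Si](C)(C)Oc1cc(O[Si](C)(C)C(C)(C)C)c2c(c1)OC(=O)C[C@H]2c1ccccc1
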